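Slowly, over 8.00 d of Thursday's run, the left-handed substrate fell to 28.3 % of the two charged together and the right-handed substrate to 42.0 %. What I had to reckon was the excess among what is left, so I looked for a rule that gives it from the progress of the left-handed substrate.

| setting | Thursday's | Sunday's | elm | cedar |
|---|---|---|---|---|
| left-handed substrate | 0.020 M | 0.020 M | 0.020 M | 0.020 M |
| right-handed substrate | 0.020 M | 0.020 M | 0.020 M | 0.020 M |
| reagent | 2 equiv | 2 equiv | 2.00 equiv | 2.00 equiv |
| free catalyst | 0.04 mol% | 0.084 mol% | 0.1 mol% | 0.06 mol% |
| remark | run made earlier | run made earlier |  |  |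
| time |  |  | 10 d | 10 d |

| run | time / d | right-handed substrate / % | left-handed substrate / % |
|---|---|---|---|
| Thursday's | 0.625 | 48.2 | 45.7 |
| Thursday's | 0.833 | 48.1 | 44.4 |
| Thursday's | 1.25 | 47.6 | 42.3 |
| Thursday's | 2.08 | 46.0 | 38.4 |
| Thursday's | 3.00 | 44.9 | 35.6 |
| Thursday's | 5.00 | 43.3 | 32.0 |
| Thursday's | 8.00 | 42.0 | 28.3 |
| Sunday's | 1.04 | 46.3 | 39.3 |
| Sunday's | 2.08 | 43.8 | 32.8 |
| Sunday's | 3.00 | 42.6 | 30.0 |
| Sunday's | 4.00 | 41.6 | 27.2 |
| Sunday's | 5.00 | 39.8 | 24.9 |
| Sunday's | 6.00 | 39.4 | 24.0 |
| Sunday's | 8.00 | 38.0 | 21.6 |

(scatter of a reading: 0.3 percentage points)

- which one finishes higher in excess of right-handed substrate over left-handed substrate among what is left of the two ("neither" within 2 percentage points) (elm / cedar / neither)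
- excess of right-handed substrate over left-handed substrate among what is left of the two at the end, elm
- excess of right-handed substrate over left-handed substrate among what is left of the two at the end, cedar

- free catalyst is single-handed; left-handed substrate and right-handed substrate are mirror images of each other, charged as a racemate, each of them at the stated concentration
- steps that have been proposed: reagent + free catalyst + left-handed substrate -> free catalyst + left-handed product; reagent <-> dormant form; reagent + free catalyst + right-handed substrate -> free catalyst + right-handed product; 2 free catalyst <-> resting dimer; 2 free catalyst -> spent catalyst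
- an excess is the difference of the two amounts in percent of their sum
- an excess is below zero if the other one leads

I called progress the logarithm of the left-handed substrate's starting share over its present share. The ratio of the two substrates' progress, the selectivity factor, read 3.26 on Thursday's last reading and 3.06 on Sunday's, so I took 3.16. That gave 0.342 as the excess gain: one minus the inverse of the factor, divided by 2. The excess is the hyperbolic tangent of gain times progress.

Progress followed loading times time. Thursday at 8.00 d and Sunday at 4.00 d differ in that product by a factor 1.05, with progress 0.569 and 0.609. Sunday's progress was 0.734 at 6.00 d and 0.839 at 8.00 d. Cedar's product lies between these, which gave progress 0.794 and an excess of 26.5 %.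

Elm lies beyond Sunday's readings. A straight line gave progress 1.05, but that was the weak link: Sunday's rate fell from 0.232 d⁻¹ to 0.0525 d⁻¹. I reforged it, taking progress as linear in the logarithm of the product from 3.00 d onward. That gave 0.972 and 32.1 %.

The forecast named elm, with 32.5 % for elm and 26.5 % for cedar, reading the falling rate as “second-order loss of catalyst”. Its elm figure stood a little above mine.

Elm finished higher, at 32.0 % against 25.2 % for cedar, and the main reason for that gap is the difference in loading of free catalyst: at elm's loading, cedar's excess goes from 25.2 % to 32.0 %.

    reagent + free catalyst + left-handed substrate → free catalyst + left-handed product (k = 500 M⁻² min⁻¹)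
    reagent ⇌ dormant form (K = 4.80, k = 1.10 × 10⁻⁴ min⁻¹)
    reagent + free catalyst + right-handed substrate → free catalyst + right-handed product (k = 160 M⁻² min⁻¹)
    2 free catalyst ⇌ resting dimer (K = 40000 M⁻¹, k = 1100 M⁻¹ min⁻¹)
    2 free catalyst → spent catalyst (k = 2.50 M⁻¹ min⁻¹)

The flask held a resting dimer, 27.0 % of the catalyst in elm at 10.0 d, and part of elm's lead rests on the way back from it: with that reverse step struck out, cedar minus elm goes from −6.8 percentage points to −0.15 points. The gain is untouched by this. Elm kept 38 % of its left-handed substrate, which gives 31.9 %. Cedar's neighbour with 8.00 equiv of reagent kept 2.9 %, which gives 83.7 %, and that flask ended at 83.3 %.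

The earlier runs and the new flask come from a simulation for an exercise; scatter was added.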